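## The problem

Target 32 is a heptameric phloroglucinol-derived polyether: seven benzene rings A–G joined only by six diaryl ether oxygens, with seventeen free phenols and no stereocentre, so the task is one of regiochemistry and C–O bond construction. Four of the ether oxygens (A1–O–B1, B4–O–C1, E4–O–F1, F4–O–G1) link a carbon flanked by two oxygenated carbons to a carbon flanked by two CH groups, and the two at ring D (C4–O–D1, D6–O–E1) follow the same pattern except that D1 has one oxygenated neighbour, D6. All rings are electron-rich and one partner of every union is di-ortho-substituted, the least favourable case for both SNAr and copper-mediated etherification. Ring D is pentaoxygenated and carries the two chains on adjacent carbons D1 and D6, so the two arms must be attached with defined regiochemistry. The free phloroglucinol and pyrogallol units are oxidised by air in base and bind metals, so all hydroxyls stay masked until the last step, and the unmasking must leave the diaryl ethers intact. Ring B opens an entry that avoids one coupling: its oxygens on B1, B3 and B5 are in the 1,3,5-relationship of a phloroglucinol (the enol form of a cyclohexane-1,3,5-trione), and B4 between B3 and B5 carries the ether oxygen to ring C. B3–B4–B5 is therefore an aryloxymalonyl unit and B2–B1–B6 an acetone unit, and the hindered B4–O bond can be made at an sp3 carbon. The price is that B1, B3 and B5 emerge as three free hydroxyls that must be told apart.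

## Retrosynthesis

32 from 31. The seventeen O–H bonds are traced back to O–methyl bonds in the heptadecamethyl ether 31. Methyl is chosen because every building block is available as its methyl ether and because methyl ethers survive base, peracid, copper and hydrogenolysis. The forward step needs a Lewis acid that cleaves aryl methyl ethers but not diaryl ethers.

31 from 17 and 30. The O–D1 bond is cut, leaving the oxygen on C4 as the phenol 17 and ring D as the aryl bromide 30. This divides seven rings into three and four. It also keeps the oxygen on the doubly flanked carbon, the direction in which copper-mediated etherification tolerates hindrance best, and D1 has only one ortho substituent. Cutting D6–O instead would need a ring D phenol flanked on both sides by large groups. The forward reaction is an Ullmann coupling of a 2,6-dimethoxyphenol with an ortho-aryloxy aryl bromide.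

30 from 21, 22 (twice) and 29. The arm D–E–F–G is cut at O–E1, O–F1 and O–G1, so that each time the oxygen stays on the hindered carbon (D6, E4, F4) and the electrophilic carbon is unhindered. For rings E and F the fluoroaldehyde 22 serves twice: its fluoride, para to the formyl group, is displaced by SNAr, and the formyl group between two methoxy groups becomes the next hindered phenol by Baeyer–Villiger oxidation (23, 25, 26, 28). No metal is involved, so the D1 bromine is untouched. Ring G is terminal and fully methylated, and comes from boronic acid 29 by a room-temperature copper-mediated coupling that also spares the C–Br bond.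

21 from 20 and 18. The D1 bromine is introduced ortho to the hydroxyl of 20, whose para position is blocked. 20 comes from the commercial aldehyde 18 by Baeyer–Villiger oxidation.

17 from 16, and 16 from 14 and 15. The benzyl group on C4–O is removed last in this fragment. Before that the O–A1 bond is cut, leaving the oxygen on B1 as phenol 14 and ring A as the iodide 15. This is the one coupling with a di-ortho-substituted halide. It is accepted because ring B leaves the annulation as a phenol at B1 and because 15 is a catalogue compound.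

14 from 11 through 12 and 13. The three hydroxyls of triol 11 are differentiated by size: B1–OH has two ortho hydrogens, B3–OH and B5–OH each sit next to the aryloxy group. A bulky silyl group goes on B1 (12), B3 and B5 are methylated (13), and the silyl group is removed (14).

11 from 9, and 9 from 6 and 7. The two ester groups of 9 are removable by saponification and decarboxylation. Ring B of 9 is then cut at B2–B3 and B5–B6 into the aryloxymalonate 6 and the oxoglutarate 7. The neighbouring option, cutting B4–O, would be an aryl–O coupling between two tetraoxygenated rings at a doubly flanked carbon, the hardest bond type in the molecule. Here that bond is already present in 6 and the ring is closed by two C-acylations. The forward reaction must give C- rather than O-acylation and cross- rather than self-condensation.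

6 from 4 and 5, and 4 from 1. The B4–O bond is made by SN2 displacement of chloride from the chloromalonate 5 by phenol 4. Phenol 4 comes from syringaldehyde 1 by benzylation (2) and Baeyer–Villiger oxidation, so the C4 oxygen of the target is the phenol oxygen of 1.

## Roads not taken

Alternative 1: Both oxygens of ring D (D1–O and D6–O) are cut at once. In the forward direction the phenoxide of 17 and then that of the E–F–G phenol 4-[3,5-dimethoxy-4-(3,4,5-trimethoxyphenoxy)phenoxy]-3,5-dimethoxyphenol A3 would displace the two chlorides of 4,5-dichloro-3-methoxy-o-benzoquinone A2 by addition–elimination. This would give the bis(aryloxy)quinone A1, to be reduced and deprotected. Merits: it is the most convergent union possible, needs no metal, and brings the D3–D5 oxygens in with the electrophile, so the hindered copper coupling of step 18 would disappear. Weak points: two successive displacements must occur in the right order and at the right carbons. C5 of A2 is a plain vinylogous acyl chloride, C4 is attenuated by the C3 methoxy group, and that methoxy group is itself a leaving group, so arm-swapped and methoxy-displaced isomers of A1, hard to separate at this size, are to be expected. Electron-rich phenoxides are also one-electron reductants and carbon nucleophiles toward an o-quinone, and A2 is neither stable nor a catalogue compound. Phenol A3 would still have to be built ring by ring, much as in steps 13 to 17. Comparison: in convergence and in the number of operations on ring D this road is better than the chosen one, which grows the E–F–G arm on ring D linearly. The chosen plan sets against it that the position of every ring D substituent is fixed by the bromine of 21, and that no redox-active quinone meets a polyphenoxide. Alternative 1 would still need 17, so the ring B annulation would serve it equally.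

Alternative 2: The F1–O and G1–O bonds are cut by adding a carbonyl group to each. In the forward direction a zerovalent nickel catalyst (Ni(cod)2 with a bisphosphine such as dcype) would extrude CO from both ester groups of the didepside 4-(benzyloxy)-2,6-dimethoxyphenyl 3,5-dimethoxy-4-[(3,4,5-trimethoxybenzoyl)oxy]benzoate A5 to give the trimer ether A4. Merits: aryl esters are the easiest bonds to make and the acids are cheap, so A5 would come from two acylations and the two hindered ether bonds of A4 from one catalytic step. That is shorter than steps 13–17, which make the same two bonds. Weak points: decarbonylative etherification is established for aryl esters of electron-poor (hetero)aromatic acids. In A5 both acyl groups are trialkoxybenzoyl, which slows oxidative addition into the C(acyl)–O bond, and both phenoxide parts are di-ortho-methoxy-substituted, which hinders C–O reductive elimination. Two extrusions at high temperature are needed in one molecule. The method also covers only the E–F–G arm and leaves the B4–O bond and ring D to other chemistry. Comparison: for its arm this road is better in step economy. The chosen plan sets against it that each arm step is of a type already shown on trialkoxyaryl substrates.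

Alternative 3: Ring C is cut at C2–C3, C1–C6 and C3–C4. In the forward direction 4-(benzyloxy)-3-ethoxycyclobut-2-en-1-one A7 would open thermally to a vinylketene and add the ethynyl ether 2-(ethynyloxy)-1,3-dimethoxy-5-(2,4,6-trimethoxyphenoxy)benzene A8. Ring opening and 6π closure would give 2-(benzyloxy)-3-ethoxy-5-[2,6-dimethoxy-4-(2,4,6-trimethoxyphenoxy)phenoxy]phenol A6. Merits: like the chosen plan it makes a ring instead of a hindered ether bond, since the B4–O–C1 oxygen arrives on the alkyne. It also delivers ring C of A6 with three distinguishable oxygens (free OH, benzyl, ethyl) by construction. In this respect it is better than the chosen plan, whose ring B emerges as a symmetric triol and depends on the steric discrimination of step 6. Weak points: A8 is an ynol ether of a di-ortho-substituted, electron-rich phenol, needing several steps and thermally fragile. A7 needs a multistep four-membered-ring synthesis. The A–B ether must already exist, made by the same kind of hindered coupling as step 9. The differentiation of C3 from C5 in A6 is not needed by the target. Comparison: the chosen plan reaches its annulation precursor 6 in three steps from 1 with bulk reagents. It sets this, and the long precedent of the malonate condensation, against the cleaner oxygen differentiation of the benzannulation.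

Key step: step 4

Remark: all malonate and oxoglutarate esters are methyl esters and the halomalonate is the chloride, so that methoxide is the only alkoxide in the key step and halogen transfer to the electron-rich phenoxide is suppressed. Compounds 1, 5, 7, 15, 18, 22 and 29 are taken to be catalogue chemicals. The target is achiral.

## Route

Step 1
Reactants: 1 syringaldehyde (4-hydroxy-3,5-dimethoxybenzaldehyde)
Product: 2 4-(benzyloxy)-3,5-dimethoxybenzaldehyde
Conditions: BnBr, K2CO3, DMF, 60 °C
Reagents that add atoms: benzyl bromide, BrCc1ccccc1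
Why: Williamson ether synthesis; the phenoxide para to the formyl group alkylates cleanly at oxygen, and benzyl is the one group on ring C that hydrogenolysis can later remove beside methyl ethers.

Step 2
Reactants: 2 4-(benzyloxy)-3,5-dimethoxybenzaldehyde
Product: 4 4-(benzyloxy)-3,5-dimethoxyphenol, via aryl formate 3 (not isolated)
Conditions: mCPBA, CH2Cl2, 0 °C to rt; then cat. K2CO3, MeOH, rt
Reagents that add atoms: 3-chloroperoxybenzoic acid (mCPBA), OOC(=O)c1cccc(Cl)c1
Why: Baeyer–Villiger oxidation of an electron-rich benzaldehyde; the trialkoxyaryl group migrates in preference to hydrogen, and the formate is then methanolysed.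

Step 3
Reactants: 4 4-(benzyloxy)-3,5-dimethoxyphenol; 5 dimethyl 2-chloropropanedioate
Product: 6 dimethyl 2-[4-(benzyloxy)-3,5-dimethoxyphenoxy]propanedioate
Conditions: K2CO3, acetone, reflux
Reagents that add atoms: none
Why: SN2 O-alkylation of a phenoxide by a halomalonate, the standard route to aryloxymalonates; it makes the B4–O–C1 ether at an sp3 carbon where the flanking oxygens of ring B are not yet in the way.

Step 4
Reactants: 6 dimethyl 2-[4-(benzyloxy)-3,5-dimethoxyphenoxy]propanedioate; 7 dimethyl 3-oxopentanedioate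
Product: 9 dimethyl 5-[4-(benzyloxy)-3,5-dimethoxyphenoxy]-2,4,6-trihydroxybenzene-1,3-dicarboxylate, via open-chain Claisen adduct 8 (not isolated)
Conditions: NaOMe (3 equiv), MeOH–toluene, 65 to 110 °C with removal of MeOH, slow addition of 7, Ar; then aq. HCl
Reagents that add atoms: none
Why: Methoxide converts 7 into its enolate, whose C2 attacks one ester carbonyl of 6 in an intermolecular Claisen condensation and, after loss of methoxide, gives the open-chain adduct 8 with the B2–B3 bond in place. The second α-carbon of the oxoglutarate unit then attacks the remaining malonate ester in a Dieckmann condensation, a 6-exo-trig closure that forms B5–B6 and ring B. Loss of the second methoxide leaves a cyclohexane-1,3,5-trione diester that enolises at once, the single hydrogen on the aryloxy-bearing carbon B4 allowing full aromatisation. The closest known reaction type is the alkoxide-mediated condensation of malonic esters with acetonedicarboxylic esters, and of malonates with themselves, to phloroglucinol carboxylates. No stereocentre is formed. The selectivity needed is C- over O-acylation and cross- over self-condensation of 7: O-acylated species and pyranones stay in equilibrium under methoxide while the doubly C-acylated product is withdrawn as its aromatic phenolate, and slow addition of 7 to an excess of 6 and NaOMe keeps 7 dilute. The α-aryloxy group raises the electrophilicity of the malonate carbonyls, and with methyl esters throughout transesterification changes nothing.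

Step 5
Reactants: 9 dimethyl 5-[4-(benzyloxy)-3,5-dimethoxyphenoxy]-2,4,6-trihydroxybenzene-1,3-dicarboxylate
Product: 11 2-[4-(benzyloxy)-3,5-dimethoxyphenoxy]benzene-1,3,5-triol, via dicarboxylic acid 10 (not isolated)
Conditions: aq. NaOH (degassed), Ar, 100 °C; then aq. HCl, 60 °C
Reagents that add atoms: none
Why: Saponification followed by protodecarboxylation; phloroglucinolcarboxylic acids lose CO2 on gentle warming in acid because the keto tautomer is a β-keto acid, and benzyl and diaryl ethers are inert to both media.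

Step 6
Reactants: 11 2-[4-(benzyloxy)-3,5-dimethoxyphenoxy]benzene-1,3,5-triol
Product: 12 2-[4-(benzyloxy)-3,5-dimethoxyphenoxy]-5-{[tri(propan-2-yl)silyl]oxy}benzene-1,3-diol
Conditions: TIPSCl (1.0 equiv), imidazole, DMF, −20 to 0 °C
Reagents that add atoms: chlorotri(propan-2-yl)silane (TIPSCl), CC(C)[Si](Cl)(C(C)C)C(C)C
Why: Sterically controlled phenol silylation; B1–OH has two ortho hydrogens whereas B3–OH and B5–OH each sit beside the aryloxy group and hydrogen-bond to it, the situation in which 2-alkoxyhydroquinones are silylated selectively at the unflanked hydroxyl.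

Step 7
Reactants: 12 2-[4-(benzyloxy)-3,5-dimethoxyphenoxy]-5-{[tri(propan-2-yl)silyl]oxy}benzene-1,3-diol
Product: 13 {4-[4-(benzyloxy)-3,5-dimethoxyphenoxy]-3,5-dimethoxyphenoxy}tri(propan-2-yl)silane
Conditions: MeI, K2CO3, acetone, 45 °C
Reagents that add atoms: iodomethane, CI
Why: Williamson methylation of the two remaining phenols; an aryl triisopropylsilyl ether is stable to K2CO3 in acetone and too hindered for silyl transfer.

Step 8
Reactants: 13 {4-[4-(benzyloxy)-3,5-dimethoxyphenoxy]-3,5-dimethoxyphenoxy}tri(propan-2-yl)silane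
Product: 14 4-[4-(benzyloxy)-3,5-dimethoxyphenoxy]-3,5-dimethoxyphenol
Conditions: Bu4NF, THF, 0 °C; aq. NH4Cl
Reagents that add atoms: none
Why: Fluoride-induced cleavage of the aryl silyl ether, driven by the Si–F bond; it frees only the B1 hydroxyl.

Step 9
Reactants: 14 4-[4-(benzyloxy)-3,5-dimethoxyphenoxy]-3,5-dimethoxyphenol; 15 2-iodo-1,3,5-trimethoxybenzene
Product: 16 2-{4-[4-(benzyloxy)-3,5-dimethoxyphenoxy]-3,5-dimethoxyphenoxy}-1,3,5-trimethoxybenzene
Conditions: CuI (10 mol%), picolinic acid (20 mol%), K3PO4, DMSO, 100 °C, Ar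
Reagents that add atoms: none
Why: Ligand-accelerated Ullmann diaryl ether synthesis; the phenol is unhindered and electron-rich, and the pairing of a 2-halo-1,3,5-trimethoxybenzene with a 3,5-dialkoxyphenol is the classical entry to phlorethol methyl ethers.

Step 10
Reactants: 16 2-{4-[4-(benzyloxy)-3,5-dimethoxyphenoxy]-3,5-dimethoxyphenoxy}-1,3,5-trimethoxybenzene
Product: 17 4-[2,6-dimethoxy-4-(2,4,6-trimethoxyphenoxy)phenoxy]-2,6-dimethoxyphenol
Conditions: H2 (1 atm), Pd/C, EtOAc–MeOH, rt
Reagents that add atoms: none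
Why: Hydrogenolysis of the benzyl ether; methyl and diaryl ethers are untouched and no halogen is present in this fragment.

Step 11
Reactants: 18 2,3,4-trimethoxybenzaldehyde
Product: 20 2,3,4-trimethoxyphenol, via aryl formate 19 (not isolated)
Conditions: mCPBA, CH2Cl2, 0 °C to rt; then cat. K2CO3, MeOH, rt
Reagents that add atoms: 3-chloroperoxybenzoic acid (mCPBA), OOC(=O)c1cccc(Cl)c1
Why: Baeyer–Villiger oxidation; ortho- and para-methoxy groups make aryl migration fast, and methanolysis frees the phenol.

Step 12
Reactants: 20 2,3,4-trimethoxyphenol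
Product: 21 6-bromo-2,3,4-trimethoxyphenol
Conditions: NBS, i-Pr2NH (cat.), CH2Cl2, −20 to 0 °C
Reagents that add atoms: N-bromosuccinimide, O=C1CCC(=O)N1Br
Why: Amine-mediated ortho-bromination of a phenol; the para position is blocked, the hydroxyl is the strongest donor, and C6 is the only free ortho position, as in the ortho-bromination of 4-methoxyphenols.

Step 13
Reactants: 21 6-bromo-2,3,4-trimethoxyphenol; 22 4-fluoro-2,6-dimethoxybenzaldehyde
Product: 23 4-(6-bromo-2,3,4-trimethoxyphenoxy)-2,6-dimethoxybenzaldehyde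
Conditions: K2CO3, DMF, 120 °C
Reagents that add atoms: none
Why: SNAr (addition–elimination) of a phenoxide on a 4-fluorobenzaldehyde; the Meisenheimer intermediate is stabilised by the para formyl group, the methoxy groups are meta to the reacting carbon, and the electron-rich aryl bromide is inert.

Step 14
Reactants: 23 4-(6-bromo-2,3,4-trimethoxyphenoxy)-2,6-dimethoxybenzaldehyde
Product: 25 4-(6-bromo-2,3,4-trimethoxyphenoxy)-2,6-dimethoxyphenol, via aryl formate 24 (not isolated)
Conditions: mCPBA, CH2Cl2, 0 °C; Me2S quench; then cat. K2CO3, MeOH, rt, Ar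
Reagents that add atoms: 3-chloroperoxybenzoic acid (mCPBA), OOC(=O)c1cccc(Cl)c1
Why: Baeyer–Villiger oxidation of a 2,6-dimethoxybenzaldehyde, for which aryl migration is strongly favoured; it turns the activating formyl group into the next hindered phenol.

Step 15
Reactants: 25 4-(6-bromo-2,3,4-trimethoxyphenoxy)-2,6-dimethoxyphenol; 22 4-fluoro-2,6-dimethoxybenzaldehyde
Product: 26 4-[4-(6-bromo-2,3,4-trimethoxyphenoxy)-2,6-dimethoxyphenoxy]-2,6-dimethoxybenzaldehyde
Conditions: K2CO3, DMF, 120 °C
Reagents that add atoms: none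
Why: The same SNAr as in step 13, now with a 2,6-dimethoxyphenoxide; phenoxides flanked by two ortho substituents are competent nucleophiles toward para-activated aryl fluorides because the electrophilic carbon is unhindered.

Step 16
Reactants: 26 4-[4-(6-bromo-2,3,4-trimethoxyphenoxy)-2,6-dimethoxyphenoxy]-2,6-dimethoxybenzaldehyde
Product: 28 4-[4-(6-bromo-2,3,4-trimethoxyphenoxy)-2,6-dimethoxyphenoxy]-2,6-dimethoxyphenol, via aryl formate 27 (not isolated)
Conditions: mCPBA, CH2Cl2, 0 °C; Me2S quench; then cat. K2CO3, MeOH, rt, Ar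
Reagents that add atoms: 3-chloroperoxybenzoic acid (mCPBA), OOC(=O)c1cccc(Cl)c1
Why: Baeyer–Villiger oxidation as in step 14, giving the F4 hydroxyl.

Step 17
Reactants: 28 4-[4-(6-bromo-2,3,4-trimethoxyphenoxy)-2,6-dimethoxyphenoxy]-2,6-dimethoxyphenol; 29 (3,4,5-trimethoxyphenyl)boronic acid
Product: 30 1-bromo-2-{4-[3,5-dimethoxy-4-(3,4,5-trimethoxyphenoxy)phenoxy]-3,5-dimethoxyphenoxy}-3,4,5-trimethoxybenzene
Conditions: Cu(OAc)2 (1.5 equiv), pyridine, 4 Å MS, CH2Cl2, air, rt
Reagents that add atoms: none
Why: Chan–Lam–Evans coupling; the aryl group passes from boron to a divalent copper phenoxide, and C–O reductive elimination follows from trivalent copper. It proceeds at room temperature with ortho-disubstituted phenols and does not insert into the C–Br bond kept for step 18.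

Step 18
Reactants: 17 4-[2,6-dimethoxy-4-(2,4,6-trimethoxyphenoxy)phenoxy]-2,6-dimethoxyphenol; 30 1-bromo-2-{4-[3,5-dimethoxy-4-(3,4,5-trimethoxyphenoxy)phenoxy]-3,5-dimethoxyphenoxy}-3,4,5-trimethoxybenzene
Product: 31 1-{4-[2,6-dimethoxy-4-(2,4,6-trimethoxyphenoxy)phenoxy]-2,6-dimethoxyphenoxy}-2-{4-[3,5-dimethoxy-4-(3,4,5-trimethoxyphenoxy)phenoxy]-3,5-dimethoxyphenoxy}-3,4,5-trimethoxybenzene
Conditions: CuI (20 mol%), picolinic acid (40 mol%), K3PO4, DMSO, 110 °C, Ar
Reagents that add atoms: none
Why: Ullmann diaryl ether synthesis with the picolinic acid ligand system developed for hindered phenols and ortho-substituted aryl halides; the oxygen sits on the doubly flanked carbon and the bromide has one ortho substituent, the pattern used for polymethoxylated diphenyl ethers.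

Step 19
Reactants: 31 1-{4-[2,6-dimethoxy-4-(2,4,6-trimethoxyphenoxy)phenoxy]-2,6-dimethoxyphenoxy}-2-{4-[3,5-dimethoxy-4-(3,4,5-trimethoxyphenoxy)phenoxy]-3,5-dimethoxyphenoxy}-3,4,5-trimethoxybenzene
Product: 32 5-{4-[2,6-dihydroxy-4-(2,4,6-trihydroxyphenoxy)phenoxy]-2,6-dihydroxyphenoxy}-4-{4-[3,5-dihydroxy-4-(3,4,5-trihydroxyphenoxy)phenoxy]-3,5-dihydroxyphenoxy}benzene-1,2,3-triol
Conditions: BBr3 (excess), CH2Cl2, −78 °C to rt, Ar; then MeOH–H2O, degassed work-up
Reagents that add atoms: none
Why: Lewis-acid demethylation of aryl methyl ethers by bromide attack on the boron-complexed methyl group; diaryl ethers have no alkyl carbon to attack and survive, so all seventeen hydroxyls are freed in one operation.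

## Compound list

1 | syringaldehyde (4-hydroxy-3,5-dimethoxybenzaldehyde) | COc1cc(C=O)cc(OC)c1O | starting material
2 | 4-(benzyloxy)-3,5-dimethoxybenzaldehyde | COc1cc(C=O)cc(OC)c1OCc1ccccc1 | intermediate
3 | 4-(benzyloxy)-3,5-dimethoxyphenyl formate | O=COc1cc(OC)c(OCc2ccccc2)c(OC)c1 | intermediate
4 | 4-(benzyloxy)-3,5-dimethoxyphenol | Oc1cc(OC)c(OCc2ccccc2)c(OC)c1 | intermediate
5 | dimethyl 2-chloropropanedioate | COC(=O)C(Cl)C(=O)OC | starting material
6 | dimethyl 2-[4-(benzyloxy)-3,5-dimethoxyphenoxy]propanedioate | COC(=O)C(Oc1cc(OC)c(OCc2ccccc2)c(OC)c1)C(=O)OC | intermediate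
7 | dimethyl 3-oxopentanedioate | COC(=O)CC(=O)CC(=O)OC | starting material
8 | dimethyl 2-{2-[4-(benzyloxy)-3,5-dimethoxyphenoxy]-3-methoxy-3-oxopropanoyl}-3-oxopentanedioate | COC(=O)CC(=O)C(C(=O)OC)C(=O)C(Oc1cc(OC)c(OCc2ccccc2)c(OC)c1)C(=O)OC | intermediate
9 | dimethyl 5-[4-(benzyloxy)-3,5-dimethoxyphenoxy]-2,4,6-trihydroxybenzene-1,3-dicarboxylate | COC(=O)c1c(O)c(C(=O)OC)c(O)c(Oc2cc(OC)c(OCc3ccccc3)c(OC)c2)c1O | intermediate
10 | 5-[4-(benzyloxy)-3,5-dimethoxyphenoxy]-2,4,6-trihydroxybenzene-1,3-dicarboxylic acid | OC(=O)c1c(O)c(C(O)=O)c(O)c(Oc2cc(OC)c(OCc3ccccc3)c(OC)c2)c1O | intermediate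
11 | 2-[4-(benzyloxy)-3,5-dimethoxyphenoxy]benzene-1,3,5-triol | Oc1cc(O)c(Oc2cc(OC)c(OCc3ccccc3)c(OC)c2)c(O)c1 | intermediate
12 | 2-[4-(benzyloxy)-3,5-dimethoxyphenoxy]-5-{[tri(propan-2-yl)silyl]oxy}benzene-1,3-diol | CC(C)[Si](Oc1cc(O)c(Oc2cc(OC)c(OCc3ccccc3)c(OC)c2)c(O)c1)(C(C)C)C(C)C | intermediate
13 | {4-[4-(benzyloxy)-3,5-dimethoxyphenoxy]-3,5-dimethoxyphenoxy}tri(propan-2-yl)silane | COc1cc(O[Si](C(C)C)(C(C)C)C(C)C)cc(OC)c1Oc1cc(OC)c(OCc2ccccc2)c(OC)c1 | intermediate
14 | 4-[4-(benzyloxy)-3,5-dimethoxyphenoxy]-3,5-dimethoxyphenol | COc1cc(O)cc(OC)c1Oc1cc(OC)c(OCc2ccccc2)c(OC)c1 | intermediate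
15 | 2-iodo-1,3,5-trimethoxybenzene | COc1cc(OC)c(I)c(OC)c1 | starting material
16 | 2-{4-[4-(benzyloxy)-3,5-dimethoxyphenoxy]-3,5-dimethoxyphenoxy}-1,3,5-trimethoxybenzene | COc1cc(OC)c(Oc2cc(OC)c(Oc3cc(OC)c(OCc4ccccc4)c(OC)c3)c(OC)c2)c(OC)c1 | intermediate
17 | 4-[2,6-dimethoxy-4-(2,4,6-trimethoxyphenoxy)phenoxy]-2,6-dimethoxyphenol | COc1cc(OC)c(Oc2cc(OC)c(Oc3cc(OC)c(O)c(OC)c3)c(OC)c2)c(OC)c1 | intermediate
18 | 2,3,4-trimethoxybenzaldehyde | COc1ccc(C=O)c(OC)c1OC | starting material
19 | 2,3,4-trimethoxyphenyl formate | COc1ccc(OC=O)c(OC)c1OC | intermediate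
20 | 2,3,4-trimethoxyphenol | COc1ccc(O)c(OC)c1OC | intermediate
21 | 6-bromo-2,3,4-trimethoxyphenol | COc1cc(Br)c(O)c(OC)c1OC | intermediate
22 | 4-fluoro-2,6-dimethoxybenzaldehyde | COc1cc(F)cc(OC)c1C=O | starting material
23 | 4-(6-bromo-2,3,4-trimethoxyphenoxy)-2,6-dimethoxybenzaldehyde | COc1cc(Oc2c(Br)cc(OC)c(OC)c2OC)cc(OC)c1C=O | intermediate
24 | 4-(6-bromo-2,3,4-trimethoxyphenoxy)-2,6-dimethoxyphenyl formate | COc1cc(Oc2c(Br)cc(OC)c(OC)c2OC)cc(OC)c1OC=O | intermediate
25 | 4-(6-bromo-2,3,4-trimethoxyphenoxy)-2,6-dimethoxyphenol | COc1cc(Oc2c(Br)cc(OC)c(OC)c2OC)cc(OC)c1O | intermediate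
26 | 4-[4-(6-bromo-2,3,4-trimethoxyphenoxy)-2,6-dimethoxyphenoxy]-2,6-dimethoxybenzaldehyde | COc1cc(Oc2c(OC)cc(Oc3c(Br)cc(OC)c(OC)c3OC)cc2OC)cc(OC)c1C=O | intermediate
27 | 4-[4-(6-bromo-2,3,4-trimethoxyphenoxy)-2,6-dimethoxyphenoxy]-2,6-dimethoxyphenyl formate | COc1cc(Oc2c(OC)cc(Oc3c(Br)cc(OC)c(OC)c3OC)cc2OC)cc(OC)c1OC=O | intermediate
28 | 4-[4-(6-bromo-2,3,4-trimethoxyphenoxy)-2,6-dimethoxyphenoxy]-2,6-dimethoxyphenol | COc1cc(Oc2c(OC)cc(Oc3c(Br)cc(OC)c(OC)c3OC)cc2OC)cc(OC)c1O | intermediate
29 | (3,4,5-trimethoxyphenyl)boronic acid | COc1cc(B(O)O)cc(OC)c1OC | starting material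
30 | 1-bromo-2-{4-[3,5-dimethoxy-4-(3,4,5-trimethoxyphenoxy)phenoxy]-3,5-dimethoxyphenoxy}-3,4,5-trimethoxybenzene | COc1cc(Oc2c(OC)cc(Oc3c(OC)cc(Oc4c(Br)cc(OC)c(OC)c4OC)cc3OC)cc2OC)cc(OC)c1OC | intermediate
31 | 1-{4-[2,6-dimethoxy-4-(2,4,6-trimethoxyphenoxy)phenoxy]-2,6-dimethoxyphenoxy}-2-{4-[3,5-dimethoxy-4-(3,4,5-trimethoxyphenoxy)phenoxy]-3,5-dimethoxyphenoxy}-3,4,5-trimethoxybenzene | COc1cc(OC)c(Oc2cc(OC)c(Oc3cc(OC)c(Oc4cc(OC)c(OC)c(OC)c4Oc4cc(OC)c(Oc5cc(OC)c(Oc6cc(OC)c(OC)c(OC)c6)c(OC)c5)c(OC)c4)c(OC)c3)c(OC)c2)c(OC)c1 | intermediate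
32 | 5-{4-[2,6-dihydroxy-4-(2,4,6-trihydroxyphenoxy)phenoxy]-2,6-dihydroxyphenoxy}-4-{4-[3,5-dihydroxy-4-(3,4,5-trihydroxyphenoxy)phenoxy]-3,5-dihydroxyphenoxy}benzene-1,2,3-triol | Oc1cc(O)c(Oc2cc(O)c(Oc3cc(O)c(Oc4cc(O)c(O)c(O)c4Oc4cc(O)c(Oc5cc(O)c(Oc6cc(O)c(O)c(O)c6)c(O)c5)c(O)c4)c(O)c3)c(O)c2)c(O)c1 | target

## Step count and risk

Total step count: 19. Longest linear sequence: 12 steps (steps 1–10, 18 and 19, from 1). The second branch (steps 11–17) has 7 steps before the union.

Steps least certain to work:

Step 4 (key step). The aryloxymalonate 6 is largely held as its enolate, whose ester carbonyls are poor electrophiles. Self-condensation of 7, or O-acylation leading to a pyranone, may then outrun the cross-condensation. Fallback, from 6 back to 9: the same two bonds are made in separate operations. Compound 6 is mono-saponified (KOH, 1 equiv, MeOH, 0 °C) to the half ester 2-[4-(benzyloxy)-3,5-dimethoxyphenoxy]-3-methoxy-3-oxopropanoic acid F1. F1 is converted with oxalyl chloride and cat. DMF into methyl 2-[4-(benzyloxy)-3,5-dimethoxyphenoxy]-3-chloro-3-oxopropanoate F2. F2 C-acylates the magnesium enolate of 7 (MgCl2, Et3N, MeCN, 0 °C) to give 8, now isolated, and 8 is closed with NaOMe in MeOH to 9.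

Step 6. Discrimination between the unflanked B1 hydroxyl and the two hydroxyls next to the aryloxy group may be incomplete, giving regioisomeric and doubly silylated material. Fallback, from 11 to 16: the selection is moved into the C–O coupling. Triol 11, in excess, is coupled directly with iodide 15 under the conditions of step 9. The two ortho-methoxy groups of the electrophile should refuse the flanked B3 and B5 oxygens, giving 2-[4-(benzyloxy)-3,5-dimethoxyphenoxy]-5-(2,4,6-trimethoxyphenoxy)benzene-1,3-diol F3. F3 is methylated (MeI, K2CO3, acetone) to 16.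

Step 9. Oxidative addition of monovalent copper to the di-ortho-methoxy iodide 15 is slow, so protodeiodination and stalled conversion may dominate. Fallback, from 14 to 16: ring A is built instead of coupled, by a second malonate annulation that needs no selectivity. Phenol 14 is alkylated with 5 (K2CO3, acetone) to dimethyl 2-{4-[4-(benzyloxy)-3,5-dimethoxyphenoxy]-3,5-dimethoxyphenoxy}propanedioate F4. F4 is condensed with 7 and NaOMe, through the open-chain adduct dimethyl 2-(2-{4-[4-(benzyloxy)-3,5-dimethoxyphenoxy]-3,5-dimethoxyphenoxy}-3-methoxy-3-oxopropanoyl)-3-oxopentanedioate F5, to dimethyl 5-{4-[4-(benzyloxy)-3,5-dimethoxyphenoxy]-3,5-dimethoxyphenoxy}-2,4,6-trihydroxybenzene-1,3-dicarboxylate F6. F6 is saponified to 5-{4-[4-(benzyloxy)-3,5-dimethoxyphenoxy]-3,5-dimethoxyphenoxy}-2,4,6-trihydroxybenzene-1,3-dicarboxylic acid F7, which decarboxylates to 2-{4-[4-(benzyloxy)-3,5-dimethoxyphenoxy]-3,5-dimethoxyphenoxy}benzene-1,3,5-triol F8. All three hydroxyls of F8 are methylated (MeI, K2CO3) to give 16.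

Step 17. The electron-rich, hindered phenol 28 may be oxidised by divalent copper and air faster than it is arylated, while 29 is lost to protodeboronation and homocoupling. Fallback, from 28 to 30: ring G is added the way rings E and F were. SNAr of 28 on 22 (K2CO3, DMF, 120 °C) gives 4-{4-[4-(6-bromo-2,3,4-trimethoxyphenoxy)-2,6-dimethoxyphenoxy]-2,6-dimethoxyphenoxy}-2,6-dimethoxybenzaldehyde F9. Baeyer–Villiger oxidation gives 4-{4-[4-(6-bromo-2,3,4-trimethoxyphenoxy)-2,6-dimethoxyphenoxy]-2,6-dimethoxyphenoxy}-2,6-dimethoxyphenyl formate F10. Methanolysis gives 4-{4-[4-(6-bromo-2,3,4-trimethoxyphenoxy)-2,6-dimethoxyphenoxy]-2,6-dimethoxyphenoxy}-2,6-dimethoxyphenol F11, and methylation (MeI, K2CO3) gives 30.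

Step 18. Coupling of a hindered phenoxide with an ortho-aryloxy, electron-rich bromide may be slow enough that hydrodebromination of 30 and oxidation of 17 take over. Fallback, from 30 to 31: the polarity of ring D is reversed. Bromine–lithium exchange on 30 (n-BuLi, THF, −78 °C), B(OMe)3 and acidic work-up give (2-{4-[3,5-dimethoxy-4-(3,4,5-trimethoxyphenoxy)phenoxy]-3,5-dimethoxyphenoxy}-3,4,5-trimethoxyphenyl)boronic acid F12. F12 is joined to 17 by a Chan–Lam–Evans coupling (Cu(OAc)2, pyridine, 4 Å MS, CH2Cl2, air, rt) to give 31.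

## Further compounds

F1 | step 4 | 2-[4-(benzyloxy)-3,5-dimethoxyphenoxy]-3-methoxy-3-oxopropanoic acid | COC(=O)C(Oc1cc(OC)c(OCc2ccccc2)c(OC)c1)C(O)=O
F2 | step 4 | methyl 2-[4-(benzyloxy)-3,5-dimethoxyphenoxy]-3-chloro-3-oxopropanoate | COC(=O)C(Oc1cc(OC)c(OCc2ccccc2)c(OC)c1)C(Cl)=O
F3 | step 6 | 2-[4-(benzyloxy)-3,5-dimethoxyphenoxy]-5-(2,4,6-trimethoxyphenoxy)benzene-1,3-diol | COc1cc(OC)c(Oc2cc(O)c(Oc3cc(OC)c(OCc4ccccc4)c(OC)c3)c(O)c2)c(OC)c1
F4 | step 9 | dimethyl 2-{4-[4-(benzyloxy)-3,5-dimethoxyphenoxy]-3,5-dimethoxyphenoxy}propanedioate | COC(=O)C(Oc1cc(OC)c(Oc2cc(OC)c(OCc3ccccc3)c(OC)c2)c(OC)c1)C(=O)OC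
F5 | step 9 | dimethyl 2-(2-{4-[4-(benzyloxy)-3,5-dimethoxyphenoxy]-3,5-dimethoxyphenoxy}-3-methoxy-3-oxopropanoyl)-3-oxopentanedioate | COC(=O)CC(=O)C(C(=O)OC)C(=O)C(Oc1cc(OC)c(Oc2cc(OC)c(OCc3ccccc3)c(OC)c2)c(OC)c1)C(=O)OC
F6 | step 9 | dimethyl 5-{4-[4-(benzyloxy)-3,5-dimethoxyphenoxy]-3,5-dimethoxyphenoxy}-2,4,6-trihydroxybenzene-1,3-dicarboxylate | COC(=O)c1c(O)c(C(=O)OC)c(O)c(Oc2cc(OC)c(Oc3cc(OC)c(OCc4ccccc4)c(OC)c3)c(OC)c2)c1O
F7 | step 9 | 5-{4-[4-(benzyloxy)-3,5-dimethoxyphenoxy]-3,5-dimethoxyphenoxy}-2,4,6-trihydroxybenzene-1,3-dicarboxylic acid | OC(=O)c1c(O)c(C(O)=O)c(O)c(Oc2cc(OC)c(Oc3cc(OC)c(OCc4ccccc4)c(OC)c3)c(OC)c2)c1O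
F8 | step 9 | 2-{4-[4-(benzyloxy)-3,5-dimethoxyphenoxy]-3,5-dimethoxyphenoxy}benzene-1,3,5-triol | Oc1cc(O)c(Oc2cc(OC)c(Oc3cc(OC)c(OCc4ccccc4)c(OC)c3)c(OC)c2)c(O)c1
F9 | step 17 | 4-{4-[4-(6-bromo-2,3,4-trimethoxyphenoxy)-2,6-dimethoxyphenoxy]-2,6-dimethoxyphenoxy}-2,6-dimethoxybenzaldehyde | COc1cc(Oc2c(OC)cc(Oc3c(OC)cc(Oc4c(Br)cc(OC)c(OC)c4OC)cc3OC)cc2OC)cc(OC)c1C=O
F10 | step 17 | 4-{4-[4-(6-bromo-2,3,4-trimethoxyphenoxy)-2,6-dimethoxyphenoxy]-2,6-dimethoxyphenoxy}-2,6-dimethoxyphenyl formate | COc1cc(Oc2c(OC)cc(Oc3c(OC)cc(Oc4c(Br)cc(OC)c(OC)c4OC)cc3OC)cc2OC)cc(OC)c1OC=O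
F11 | step 17 | 4-{4-[4-(6-bromo-2,3,4-trimethoxyphenoxy)-2,6-dimethoxyphenoxy]-2,6-dimethoxyphenoxy}-2,6-dimethoxyphenol | COc1cc(Oc2c(OC)cc(Oc3c(OC)cc(Oc4c(Br)cc(OC)c(OC)c4OC)cc3OC)cc2OC)cc(OC)c1O
F12 | step 18 | (2-{4-[3,5-dimethoxy-4-(3,4,5-trimethoxyphenoxy)phenoxy]-3,5-dimethoxyphenoxy}-3,4,5-trimethoxyphenyl)boronic acid | COc1cc(Oc2c(OC)cc(Oc3c(OC)cc(Oc4c(B(O)O)cc(OC)c(OC)c4OC)cc3OC)cc2OC)cc(OC)c1OC
A1 | alternative 1 | 4-{4-[3,5-dimethoxy-4-(3,4,5-trimethoxyphenoxy)phenoxy]-3,5-dimethoxyphenoxy}-5-{4-[2,6-dimethoxy-4-(2,4,6-trimethoxyphenoxy)phenoxy]-2,6-dimethoxyphenoxy}-3-methoxycyclohexa-3,5-diene-1,2-dione | O=C1C=C(Oc3c(OC)cc(Oc2c(OC)cc(Oc7c(OC)cc(OC)cc7OC)cc2OC)cc3OC)C(Oc4cc(OC)c(Oc5cc(OC)c(Oc6cc(OC)c(OC)c(OC)c6)c(OC)c5)c(OC)c4)=C(OC)C1=O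
A2 | alternative 1 | 4,5-dichloro-3-methoxycyclohexa-3,5-diene-1,2-dione | COC1=C(Cl)C(Cl)=CC(=O)C1=O
A3 | alternative 1 | 4-[3,5-dimethoxy-4-(3,4,5-trimethoxyphenoxy)phenoxy]-3,5-dimethoxyphenol | COc1cc(O)cc(OC)c1Oc1cc(OC)c(Oc2cc(OC)c(OC)c(OC)c2)c(OC)c1
A4 | alternative 2 | 5-(benzyloxy)-2-[3,5-dimethoxy-4-(3,4,5-trimethoxyphenoxy)phenoxy]-1,3-dimethoxybenzene | COc1cc(OCc2ccccc2)cc(OC)c1Oc1cc(OC)c(Oc2cc(OC)c(OC)c(OC)c2)c(OC)c1
A5 | alternative 2 | 4-(benzyloxy)-2,6-dimethoxyphenyl 3,5-dimethoxy-4-[(3,4,5-trimethoxybenzoyl)oxy]benzoate | COc1cc(OCc2ccccc2)cc(OC)c1OC(=O)c1cc(OC)c(OC(=O)c2cc(OC)c(OC)c(OC)c2)c(OC)c1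
A6 | alternative 3 | 2-(benzyloxy)-3-ethoxy-5-[2,6-dimethoxy-4-(2,4,6-trimethoxyphenoxy)phenoxy]phenol | CCOc1cc(Oc2c(OC)cc(Oc3c(OC)cc(OC)cc3OC)cc2OC)cc(O)c1OCc1ccccc1
A7 | alternative 3 | 4-(benzyloxy)-3-ethoxycyclobut-2-en-1-one | CCOC1=CC(=O)C1OCc1ccccc1
A8 | alternative 3 | 2-(ethynyloxy)-1,3-dimethoxy-5-(2,4,6-trimethoxyphenoxy)benzene | C#COc1c(OC)cc(Oc2c(OC)cc(OC)cc2OC)cc1OC
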